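Both ring bonds to C2 of the dihydrofuran (O1, C2, C3, C3a, C7a) are cut. C2 is bonded to the aryl oxygen O1, to the benzylic carbon C3 and to C1' of the cyclohexene ring (C1'–C6', cis-diol at C3'/C4'). This one carbon, with the whole cyclohexene attached, is therefore brought in as an allylic sulfonium ylide. A single operation joins it to an ester-substituted ortho-quinone methide, makes C2–C3 and O1–C2, closes the ring and sets C2/C3 trans. The precursors are a racemic α-tosyl arylacetate carrying a free ortho phenol and an enantiopure cyclohexenylmethyl sulfonium salt. Its twofold-symmetric chiral thiolane, bound directly to C2, decides the absolute sense.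

Key step: step 15

Numbering: benzofuran numbers for O1 to C7a. Primed numbers are used for the cyclohexene, with C1' on C2, C3' the allylic carbinol carbon and C4' its neighbour.
Assumption: the (2S,5S)-thiolane is taken to expose the same ylide face to the quinone methide as sulfides of this class expose to aldehydes in epoxidation. If a trial shows the opposite sense, the enantiomeric sulfide, made the same way from the enantiomeric diol, is used with no other change.

Step 1
Reactants: 1 dihydroconiferyl alcohol [4-(3-hydroxypropyl)-2-methoxyphenol]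
Product: 2 4-[3-(tert-butyldimethylsilyloxy)propyl]-2-methoxyphenol
Conditions: TBSCl (1.05 equiv), imidazole (2.2 equiv), CH2Cl2, 0 °C
Reagents that add atoms: tert-butyldimethylsilyl chloride, CC(C)(C)[Si](C)(C)Cl
Why: Chemoselective silyl ether formation, in which the unhindered primary alcohol is silylated faster than the hydrogen-bonded guaiacol OH and any aryl silyl ether formed is the more labile one and is shed on aqueous work-up.

Step 2
Reactants: 2 4-[3-(tert-butyldimethylsilyloxy)propyl]-2-methoxyphenol; 3 ethyl glyoxylate
Product: 5 racemic ethyl 2-hydroxy-2-{2-hydroxy-3-methoxy-5-[3-(tert-butyldimethylsilyloxy)propyl]phenyl}acetate, via bromomagnesium phenolate 4 (not isolated)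
Conditions: EtMgBr (1.0 equiv), Et2O, 0 °C; solvent change to CH2Cl2; 3 (1.5 equiv, freshly distilled), −10 °C→rt; aq NH4Cl
Reagents that add atoms: ethylmagnesium bromide, CC[Mg]Br (Mg and Br of 4 only)
Why: Ortho-specific hydroxyalkylation of a magnesium phenolate (chelation-directed Friedel–Crafts type), in which magnesium binds phenolate oxygen and aldehyde together and delivers the glyoxylate to the only free ortho carbon, the para position being blocked by the side chain, while the new carbinol centre is racemic and is erased in step 15.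

Step 3
Reactants: 5 racemic 2-hydroxymandelate
Product: 7 racemic ethyl 2-{2-hydroxy-3-methoxy-5-[3-(tert-butyldimethylsilyloxy)propyl]phenyl}-2-(p-tolylsulfonyl)acetate, via α-bromo ester 6 (not isolated)
Conditions: PPh3 (1.15 equiv), CBr4 (1.15 equiv), CH2Cl2, −20→0 °C; then TolSO2Na (2.0 equiv), DMF, 0 °C→rt
Reagents that add atoms: carbon tetrabromide, BrC(Br)(Br)Br (bromine of 6 only); sodium p-toluenesulfinate, [Na+].[O-]S(=O)c1ccc(C)cc1
Why: Appel bromination runs under nearly neutral conditions that spare silyl ether and phenol, and the soft sulfinate then displaces the α-bromo ester through sulfur in a carbonyl-accelerated SN2 reaction, which avoids the acid-driven ionisation that an ester-bearing benzylic alcohol resists, the centre staying racemic.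

Step 4
Reactants: 8 (2R,5R)-hexane-2,5-diol
Product: 9 (2R,5R)-hexane-2,5-diyl dimethanesulfonate
Conditions: MsCl (2.4 equiv), Et3N (3.0 equiv), CH2Cl2, −10→0 °C
Reagents that add atoms: methanesulfonyl chloride, CS(=O)(=O)Cl
Why: Standard mesylation of secondary alcohols, with the C–O bonds and both stereocentres untouched.

Step 5
Reactants: 9 (2R,5R)-dimesylate
Product: 10 (2S,5S)-2,5-dimethylthiolane
Conditions: Na2S·9H2O (1.5 equiv), EtOH, rt→40 °C; distillation
Reagents that add atoms: sodium sulfide, [Na+].[Na+].[S-2]
Why: Double SN2 displacement by sulfide, the second one a 5-exo-tet ring closure, inverts both secondary centres cleanly and so turns the R,R diester into the S,S thiolane.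

Step 6
Reactants: 11 2,3-O-isopropylidene-D-erythronolactone (3aR,6aR)
Product: 12 2,3-O-isopropylidene-D-erythrose (lactol as anomer mixture)
Conditions: iBu2AlH (DIBAL-H, 1.1 equiv), CH2Cl2, −78 °C; aq potassium sodium tartrate
Reagents that add atoms: none
Why: Partial reduction of a γ-lactone, in which the aluminium hemiacetal does not collapse at low temperature, so reduction stops at the lactol and the two acetonide-bearing stereocentres are untouched.

Step 7
Reactants: 12 2,3-O-isopropylidene-D-erythrose
Product: 13 [(4R,5S)-2,2-dimethyl-5-vinyl-1,3-dioxolan-4-yl]methanol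
Conditions: Ph3PCH3Br (3.0 equiv), KOtBu (2.9 equiv), THF, 0 °C→rt
Reagents that add atoms: methyltriphenylphosphonium bromide, [Br-].C[P+](c1ccccc1)(c1ccccc1)c1ccccc1
Why: Wittig methylenation of the open hydroxy aldehyde form of the lactol by a non-stabilised ylide, fast enough to outrun α-epimerisation, turns lactone C1 into the future C2' so that lactone C2, C3 and C4 become C3' (S), C4' (R) and C5'.

Step 8
Reactants: 13 vinyl dioxolane methanol
Product: 14 (4S,5S)-4-(iodomethyl)-2,2-dimethyl-5-vinyl-1,3-dioxolane
Conditions: I2 (1.2 equiv), PPh3 (1.2 equiv), imidazole (2.5 equiv), THF, 0 °C→rt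
Reagents that add atoms: iodine, II
Why: Appel-type iodination (Garegg–Samuelsson conditions) of a primary alcohol by SN2 at CH2, with no stereocentre involved (only the descriptor at C4 changes) and the acetonide stable in the buffered medium.

Step 9
Reactants: 15 ethyl 2-(bromomethyl)acrylate
Product: 16 ethyl 2-(p-tolylsulfonylmethyl)acrylate
Conditions: TolSO2Na (1.1 equiv), MeOH, reflux
Reagents that add atoms: sodium p-toluenesulfinate, [Na+].[O-]S(=O)c1ccc(C)cc1
Why: Displacement of a reactive allylic bromide by the sulfur atom of the sulfinate, where direct SN2 attack and attack with allylic shift give the same sulfone.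

Step 10
Reactants: 14 iodide; 16 allyl sulfone
Product: 17 ethyl 4-[(4R,5S)-2,2-dimethyl-5-vinyl-1,3-dioxolan-4-yl]-2-methylidenebutanoate
Conditions: 16 (2.5 equiv), (Bu3Sn)2 (1.2 equiv), PhH, hν (sunlamp), 40 °C
Reagents that add atoms: none
Why: Keck-type radical allylation by addition–fragmentation, in which a stannyl radical abstracts iodine, the nucleophilic primary radical at C5' adds to the electron-poor alkene of 16 (C5'–C6' bond) and β-scission of the sulfonyl radical, which carries the chain through the distannane, restores a 1,1-disubstituted alkene, while a β-oxygenated radical does not fragment and a 4-pentenyl radical does not cyclise at a competitive rate.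

Step 11
Reactants: 17 diene ester
Product: 18 ethyl (3aS,7aR)-2,2-dimethyl-3a,6,7,7a-tetrahydro-1,3-benzodioxole-5-carboxylate
Conditions: second-generation Grubbs catalyst, RuCl2(=CHPh)(PCy3)(SIMes) (5 mol %), CH2Cl2 (0.01 M), reflux
Reagents that add atoms: none
Why: Ring-closing metathesis, in which the catalyst loads on the monosubstituted vinyl group and closes on the 1,1-disubstituted acrylate to a strain-free cis-fused cyclohexene (C1'=C2'), driven by loss of ethene and touching no stereocentre.

Step 12
Reactants: 18 cyclohexenecarboxylate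
Product: 19 [(3aS,7aR)-2,2-dimethyl-3a,6,7,7a-tetrahydro-1,3-benzodioxol-5-yl]methanol
Conditions: iBu2AlH (2.5 equiv), CH2Cl2, −78 °C; aq potassium sodium tartrate
Reagents that add atoms: none
Why: 1,2-Reduction of a conjugated ester by DIBAL-H gives the allylic alcohol without touching alkene or acetonide.

Step 13
Reactants: 19 allylic alcohol
Product: 20 (3aS,7aR)-5-(bromomethyl)-2,2-dimethyl-3a,6,7,7a-tetrahydro-1,3-benzodioxole
Conditions: CBr4 (1.2 equiv), PPh3 (1.25 equiv), CH2Cl2, 0 °C
Reagents that add atoms: carbon tetrabromide, BrC(Br)(Br)Br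
Why: Appel bromination of a primary allylic alcohol proceeds by direct SN2 under neutral conditions, so neither allylic shift nor acetonide loss is expected.

Step 14
Reactants: 20 allylic bromide; 10 (2S,5S)-2,5-dimethylthiolane
Product: 21 (2S,5S)-1-{[(3aS,7aR)-2,2-dimethyl-3a,6,7,7a-tetrahydro-1,3-benzodioxol-5-yl]methyl}-2,5-dimethylthiolan-1-ium tetrafluoroborate
Conditions: 10 (1.5 equiv), AgBF4 (1.05 equiv), CH2Cl2, 0 °C→rt, dark; filtration
Reagents that add atoms: silver tetrafluoroborate, [Ag+].F[B-](F)(F)F (counter-ion)
Why: S-alkylation of a dialkyl sulfide by a primary allylic bromide, driven to completion by precipitation of AgBr, where the twofold symmetry of 10 makes both lone pairs equivalent so that one salt forms and the non-nucleophilic anion cannot dealkylate it.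

Step 15
Reactants: 7 racemic α-tosyl arylacetate; 21 sulfonium tetrafluoroborate
Product: 25 ethyl (2S,3S)-trans-2-[(3aS,7aR)-2,2-dimethyl-3a,6,7,7a-tetrahydro-1,3-benzodioxol-5-yl]-7-methoxy-5-[3-(tert-butyldimethylsilyloxy)propyl]-2,3-dihydro-1-benzofuran-3-carboxylate, via ortho-quinone methide 22 (not isolated), via allylic ylide 23 (not isolated), via betaine 24 (not isolated)
Conditions: 21 (1.0 equiv), Cs2CO3 (3.0 equiv, ground), MeCN, −10 °C; 7 (1.2 equiv) added slowly; →rt; then DBU (0.2 equiv), rt
Reagents that add atoms: none
Why: Cs2CO3 deprotonates the phenol of 7, the phenoxide expels p-toluenesulfinate to give quinone methide 22, the same base converts 21 into allylic ylide 23, the α-carbon of 23 adds to the exocyclic methide carbon with rearomatisation (C2–C3 bond) to give betaine 24, and phenoxide O1 displaces the thiolane from C2 with inversion (O1–C2 bond). The closest known reaction type is the trans-selective formal (4+1) annulation of sulfonium ylides with ortho-quinone methides released by carbonate bases from 2-(1-tosylalkyl)phenols, and the release of an ester-bearing acceptor from a sulfone with an acidic C–H has its parallel in α-sulfonyl glycinates, which give imino esters under the same bases. The one new ring, the dihydrofuran, closes by 5-exo-tet SN2 displacement at an allylic sulfonium carbon. C2 is controlled by the (2S,5S)-thiolane and not by the remote acetonide centres: the ylide holds its alkenyl group beside the sulfur lone pair, the methyl group cis to the ylide carbon shields one face, bonding on the open face followed by inversion gives 2S as in epoxidations with sulfides of this class, and since aromatisation makes the addition irreversible this result does not depend on which face of 22 reacts. C3 is controlled by C2, because the less crowded anti betaine closes faster and the acidic C3–H between arene and ester allows carbonate or DBU to drain any cis isomer into the more stable trans (2S,3S) ester. The step needs α- rather than γ-attack, conjugate rather than carbonyl addition and a long-lived salt, which are secured by the hindered secondary γ-carbon C2' next to the C3' oxygen, by the gain in aromaticity, by an ester substituent that offers no neighbouring C–H for tautomerisation to a vinylphenol, by a tetrafluoroborate anion that cannot return 21 to an O-alkylating allyl bromide and by tertiary α'-hydrogens that slow the competing [2,3] shift.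

Step 16
Reactants: 25 trans-dihydrobenzofuran ester
Product: 26 {(2S,3R)-2-[(3aS,7aR)-2,2-dimethyl-3a,6,7,7a-tetrahydro-1,3-benzodioxol-5-yl]-7-methoxy-5-[3-(tert-butyldimethylsilyloxy)propyl]-2,3-dihydro-1-benzofuran-3-yl}methanol
Conditions: iBu2AlH (3.0 equiv), CH2Cl2, −78→−20 °C; aq potassium sodium tartrate
Reagents that add atoms: none
Why: Ester reduction with a non-basic aluminium hydride at low temperature turns the C3 ester into the hydroxymethyl group without enolisation, so C3 is not epimerised (only its descriptor changes) and the ring is not opened by β-elimination of O1.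

Step 17
Reactants: 26 protected triol
Product: 27 (1R,2S)-4-[(2S,3R)-3-(hydroxymethyl)-5-(3-hydroxypropyl)-7-methoxy-2,3-dihydro-1-benzofuran-2-yl]cyclohex-3-ene-1,2-diol
Conditions: AcOH/THF/H2O (3:1:1), 45 °C
Reagents that add atoms: none
Why: Acid hydrolysis removes the primary silyl ether and the acetonide in one operation, and acetic acid is too weak to ionise the allylic C3' alcohol or the allylic C2–O1 ether, so all four stereocentres are kept.

Compound list
1 | dihydroconiferyl alcohol, 4-(3-hydroxypropyl)-2-methoxyphenol | COc1cc(CCCO)ccc1O | starting material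
2 | 4-[3-(tert-butyldimethylsilyloxy)propyl]-2-methoxyphenol | COc1cc(CCCO[Si](C)(C)C(C)(C)C)ccc1O | intermediate
3 | ethyl glyoxylate | CCOC(=O)C=O | starting material
4 | bromomagnesium phenolate of 2 (not isolated) | COc1cc(CCCO[Si](C)(C)C(C)(C)C)ccc1O[Mg]Br | intermediate
5 | racemic ethyl 2-hydroxy-2-{2-hydroxy-3-methoxy-5-[3-(TBSO)propyl]phenyl}acetate | CCOC(=O)C(O)c1cc(CCCO[Si](C)(C)C(C)(C)C)cc(OC)c1O | intermediate
6 | racemic ethyl 2-bromo-2-{2-hydroxy-3-methoxy-5-[3-(TBSO)propyl]phenyl}acetate (not isolated) | CCOC(=O)C(Br)c1cc(CCCO[Si](C)(C)C(C)(C)C)cc(OC)c1O | intermediate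
7 | racemic ethyl 2-{2-hydroxy-3-methoxy-5-[3-(TBSO)propyl]phenyl}-2-(p-tolylsulfonyl)acetate | CCOC(=O)C(c1cc(CCCO[Si](C)(C)C(C)(C)C)cc(OC)c1O)S(=O)(=O)c1ccc(C)cc1 | intermediate
8 | (2R,5R)-hexane-2,5-diol | C[C@@H](O)CC[C@@H](C)O | starting material
9 | (2R,5R)-hexane-2,5-diyl dimethanesulfonate | C[C@@H](OS(C)(=O)=O)CC[C@@H](C)OS(C)(=O)=O | intermediate
10 | (2S,5S)-2,5-dimethylthiolane | C[C@H]1CC[C@H](C)S1 | intermediate
11 | 2,3-O-isopropylidene-D-erythronolactone | O=C1[C@H](OC2(C)C)[C@H](O2)CO1 | starting material
12 | 2,3-O-isopropylidene-D-erythrose, lactol, anomeric centre open | OC1[C@H](OC2(C)C)[C@H](O2)CO1 | intermediate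
13 | [(4R,5S)-2,2-dimethyl-5-vinyl-1,3-dioxolan-4-yl]methanol | C=C[C@H](OC1(C)C)[C@H](O1)CO | intermediate
14 | (4S,5S)-4-(iodomethyl)-2,2-dimethyl-5-vinyl-1,3-dioxolane | C=C[C@H](OC1(C)C)[C@H](O1)CI | intermediate
15 | ethyl 2-(bromomethyl)acrylate | C=C(CBr)C(=O)OCC | starting material
16 | ethyl 2-(p-tolylsulfonylmethyl)acrylate | C=C(CS(=O)(=O)c1ccc(C)cc1)C(=O)OCC | intermediate
17 | ethyl 4-[(4R,5S)-2,2-dimethyl-5-vinyl-1,3-dioxolan-4-yl]-2-methylidenebutanoate | C=C[C@H](OC1(C)C)[C@H](O1)CCC(=C)C(=O)OCC | intermediate
18 | ethyl (3aS,7aR)-2,2-dimethyl-3a,6,7,7a-tetrahydro-1,3-benzodioxole-5-carboxylate | CCOC(=O)C1=C[C@H](OC2(C)C)[C@H](O2)CC1 | intermediate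
19 | [(3aS,7aR)-2,2-dimethyl-3a,6,7,7a-tetrahydro-1,3-benzodioxol-5-yl]methanol | OCC1=C[C@H](OC2(C)C)[C@H](O2)CC1 | intermediate
20 | (3aS,7aR)-5-(bromomethyl)-2,2-dimethyl-3a,6,7,7a-tetrahydro-1,3-benzodioxole | BrCC1=C[C@H](OC2(C)C)[C@H](O2)CC1 | intermediate
21 | (2S,5S)-2,5-dimethylthiolanium salt of the cyclohexenylmethyl group, tetrafluoroborate | F[B-](F)(F)F.C[C@H]1CC[C@H](C)[S+]1CC1=C[C@H](OC2(C)C)[C@H](O2)CC1 | intermediate
22 | ester-bearing ortho-quinone methide, E isomer drawn (not isolated) | CCOC(=O)/C=C1\C=C(CCCO[Si](C)(C)C(C)(C)C)C=C(OC)C1=O | intermediate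
23 | allylic sulfonium ylide from 21 (not isolated) | C[C@H]1CC[C@H](C)[S+]1[CH-]C1=C[C@H](OC2(C)C)[C@H](O2)CC1 | intermediate
24 | betaine, phenoxide beside the allylic sulfonium carbon (not isolated) | CCOC(=O)[C@@H](c1cc(CCCO[Si](C)(C)C(C)(C)C)cc(OC)c1[O-])[C@@H]([S+]1[C@@H](C)CC[C@@H]1C)C1=C[C@H](OC2(C)C)[C@H](O2)CC1 | intermediate
25 | ethyl (2S,3S)-trans-2-cyclohexenyl-2,3-dihydrobenzofuran-3-carboxylate, acetonide and TBS ether in place | COc1cc(CCCO[Si](C)(C)C(C)(C)C)cc2c1O[C@H](C1=C[C@H](OC3(C)C)[C@H](O3)CC1)[C@H]2C(=O)OCC | intermediate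
26 | (2S,3R)-3-hydroxymethyl compound, acetonide and TBS ether in place | COc1cc(CCCO[Si](C)(C)C(C)(C)C)cc2c1O[C@H](C1=C[C@H](OC3(C)C)[C@H](O3)CC1)[C@H]2CO | intermediate
27 | (1R,2S)-4-[(2S,3R)-3-(hydroxymethyl)-5-(3-hydroxypropyl)-7-methoxy-2,3-dihydro-1-benzofuran-2-yl]cyclohex-3-ene-1,2-diol, (2S,3R,3'S,4'R) | COc1cc(CCCO)cc2c1O[C@H](C1=C[C@H](O)[C@H](O)CC1)[C@H]2CO | target

Total step count: 17. Longest linear sequence: 11 steps (from 11 through steps 6, 7, 8 and 10 to 17).

Steps most likely to fail

1) Step 15.
- **What may go wrong:**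
  - Facial control at the ylide carbon may be incomplete.
  - The quinone methide may be released too slowly because base parks 7 as its carbon anion.
  - Sulfinate or phenoxide may dealkylate the sulfonium salt.
  - The ylide may decay through loss of the allylic C3' alkoxide.
- **Fallback (sets out from 7 and 20, comes back at 25):** the ring is closed by carbene C–H insertion instead of annulation. Reductive desulfonylation of 7 with Al(Hg) in wet THF gives ethyl 2-{2-hydroxy-3-methoxy-5-[3-(TBSO)propyl]phenyl}acetate F1. Its phenol is alkylated with bromide 20 (K2CO3, DMF) to the allylic aryl ether F2. Diazo transfer (4-acetamidobenzenesulfonyl azide, DBU, MeCN) gives the aryldiazoacetate F3. A chiral dirhodium carboxylate, dirhodium tetrakis[N-phthaloyl-(R)-tert-leucinate], Rh2(R-PTTL)4, or its enantiomer as the 2S sense requires, then inserts the donor/acceptor carbene into the O–CH2 group. That group is activated by oxygen and alkene alike, and the trisubstituted alkene resists cyclopropanation. The product is the cis-(2S,3R)-dihydrobenzofuran ester F4, and DBU then epimerises C3 to give 25.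

2) Step 3.
- **What may go wrong:**
  - The silyl ether may be attacked by the bromophosphonium reagent.
  - The bromo phenol may lose HBr early and oligomerise.
  - The sulfinate may be alkylated at oxygen instead of sulfur.
- **Fallback (sets out from 5, comes back at 7):** substitution runs by base-induced elimination–addition instead of SN2. Acetylation (Ac2O, pyridine) gives the diacetate F5. K2CO3 in EtOH then cleaves the aryl acetate and the phenoxide expels the benzylic acetate. TolSO2Na, present in excess, adds to the transient quinone methide. The acidic C–H of the adduct holds it as its anion until a mild acid quench delivers 7.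

3) Step 10.
- **What may go wrong:**
  - The radical chains may be short.
  - The radical may add to the acrylate product and telomerise.
  - The radical may be reduced prematurely.
- **Fallback (sets out from 13, comes back at 19):** the C5'–C6' bond is made by polar coupling. Tf2O and 2,6-lutidine (CH2Cl2, −78 °C) give the primary triflate F6. Dilithiated 2-methylprop-2-en-1-ol (n-BuLi, TMEDA, Et2O) displaces the triflate through carbon to give the dienol F7. Ring-closing metathesis with the second-generation Grubbs catalyst, RuCl2(=CHPh)(PCy3)(SIMes), then gives 19 directly.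

Further compounds
F1 | step 15 | ethyl 2-{2-hydroxy-3-methoxy-5-[3-(tert-butyldimethylsilyloxy)propyl]phenyl}acetate | CCOC(=O)Cc1cc(CCCO[Si](C)(C)C(C)(C)C)cc(OC)c1O
F2 | step 15 | ethyl 2-{2-{[(3aS,7aR)-2,2-dimethyl-3a,6,7,7a-tetrahydro-1,3-benzodioxol-5-yl]methoxy}-3-methoxy-5-[3-(TBSO)propyl]phenyl}acetate | CCOC(=O)Cc1cc(CCCO[Si](C)(C)C(C)(C)C)cc(OC)c1OCC1=C[C@H](OC2(C)C)[C@H](O2)CC1
F3 | step 15 | the corresponding ethyl 2-aryl-2-diazoacetate | CCOC(=O)C(=[N+]=[N-])c1cc(CCCO[Si](C)(C)C(C)(C)C)cc(OC)c1OCC1=C[C@H](OC2(C)C)[C@H](O2)CC1
F4 | step 15 | ethyl (2S,3R)-cis-2-cyclohexenyl-2,3-dihydrobenzofuran-3-carboxylate, C3 epimer of 25 | COc1cc(CCCO[Si](C)(C)C(C)(C)C)cc2c1O[C@H](C1=C[C@H](OC3(C)C)[C@H](O3)CC1)[C@@H]2C(=O)OCC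
F5 | step 3 | racemic ethyl 2-acetoxy-2-{2-acetoxy-3-methoxy-5-[3-(TBSO)propyl]phenyl}acetate | CCOC(=O)C(OC(C)=O)c1cc(CCCO[Si](C)(C)C(C)(C)C)cc(OC)c1OC(C)=O
F6 | step 10 | [(4R,5S)-2,2-dimethyl-5-vinyl-1,3-dioxolan-4-yl]methyl trifluoromethanesulfonate | C=C[C@H](OC1(C)C)[C@H](O1)COS(=O)(=O)C(F)(F)F
F7 | step 10 | 4-[(4R,5S)-2,2-dimethyl-5-vinyl-1,3-dioxolan-4-yl]-2-methylidenebutan-1-ol | C=C[C@H](OC1(C)C)[C@H](O1)CCC(=C)CO
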